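**Retrosynthetic overview**
1. Ester C–O bond: the carboxylate of the cyclohexenyl acrylic acid opens a spiro-epoxide at its CH2, which unveils the tertiary alcohol with its configuration intact.
2. Seven-membered lactone: Horner–Wadsworth–Emmons olefination of a ring aldehyde, then lactonization of the new CH2OH onto the cis methyl ester.
3. The cis aldehyde/ester pair comes from ozonolysis of a cis-fused 1-bromocyclohexa-1,3-diene, the CO2-extrusion product of the Diels–Alder adduct of (S)-cryptone and 3-bromo-2-pyrone. That cycloaddition closes the lactone bridge and the etheno bridge at once and sets both ring-fusion centres; a sulfur ylide then adds the spiro-epoxide from the face the cage leaves open.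
4. Acid half: the same (S)-cryptone by conjugate vinylation/enol triflation, vinyl ozonolysis, the same olefination reagent and Stille hydroxymethylation.
5. Ring order: cyclohexenone (Michael/aldol) → 2-oxabicyclo[2.2.2]octene (Diels–Alder) → oxirane → bicycle unravelled → seven-membered lactone.

Assumption: the (S)-prolinol ether of step 1 gives the (S)-aldehyde (usual facial model for diarylprolinol ethers); if the sense is opposite, the (R)-catalyst is used and nothing else changes.

**Route**

Step 1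
Reactants: 1 3-methylbutanal; 2 but-3-en-2-one
Product: 3 (2S)-5-oxo-2-(propan-2-yl)hexanal
Conditions: (S)-2-(methoxydiphenylmethyl)pyrrolidine (5 mol%), ethyl 3,4-dihydroxybenzoate (20 mol%), neat, 4 °C
Reagents that add atoms: none
Why: Enamine-catalysed Michael addition; the diphenyl(methoxy)methyl group shields one face of the (E)-enamine, so the enone adds to the open face and the α-carbon becomes S.

Step 2
Reactants: 3 (2S)-5-oxo-2-(propan-2-yl)hexanal
Product: 5 (4S)-4-(propan-2-yl)cyclohex-2-en-1-one ((S)-cryptone), via ketol 4 (not isolated)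
Conditions: LiOH, iPrOH, 25 °C
Reagents that add atoms: none
Why: Intramolecular aldol condensation (Robinson-type closure) of the methyl ketone onto the aldehyde; the stereocentre is not involved.

Step 3
Reactants: 5 (S)-cryptone; 6 3-bromo-2H-pyran-2-one
Product: 7 endo Diels–Alder adduct 4-bromo-8-(propan-2-yl)hexahydro-1H-1,4-ethenoisochromene-3,5-dione (8S; new C–C bonds cis to each other and trans to isopropyl; C–Br bridgehead on the carbon next to the ketone)
Conditions: CH2Cl2, 12 kbar, 25 °C, 72 h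
Reagents that add atoms: none
Why: Diels–Alder cycloaddition of the ambiphilic bromopyrone, closing the lactone bridge and the etheno bridge together; suprafacial addition makes both new bonds cis, the diene approaches the enone face opposite the isopropyl group, and the brominated terminus bonds to the enone α-carbon as with acrylate-type dienophiles (endo and exo adducts converge in step 5).

Step 4
Reactants: 7 Diels–Alder adduct
Product: 8 4-bromo-8-(propan-2-yl)hexahydrospiro[1,4-ethenoisochromene-5,2'-oxiran]-3-one (oxirane oxygen syn to the bridge bonds)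
Conditions: Me3SI, KN(SiMe3)2, THF, −10 to 0 °C
Reagents that add atoms: trimethylsulfonium iodide, C[S+](C)C.[I-]
Why: Corey–Chaykovsky epoxidation; the methylide attacks the ketone from the face opposite the bicyclic cage (axial attack), so CH2 ends trans and O cis to the bridge bonds, which fixes the tertiary carbinol centre.

Step 5
Reactants: 8 spiro-epoxide adduct
Product: 9 (1R,4S,4aS,8aS)-8-bromo-4-(propan-2-yl)-3,4,4a,8a-tetrahydro-2H-spiro[naphthalene-1,2'-oxirane]
Conditions: toluene, 120 °C, sealed tube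
Reagents that add atoms: none
Why: Retro-Diels–Alder extrusion of CO2 from the bridged lactone gives the cis-fused 1-bromocyclohexa-1,3-diene; the ring-fusion centres set in step 3 are untouched.

Step 6
Reactants: 9 bromodiene spiro-epoxide
Product: 11 methyl (3R,4S,5S,6S)-5-formyl-6-(propan-2-yl)-1-oxaspiro[2.5]octane-4-carboxylate, via acyl bromide 10 (not isolated)
Conditions: O3, CH2Cl2/MeOH (4:1), NaHCO3, −78 °C; then Me2S, −78 to 20 °C
Reagents that add atoms: ozone, [O-][O+]=O; methanol, CO
Why: Ozonolysis of both diene double bonds excises the two inner carbons; the bromo-substituted carbon leaves as an acyl bromide that methanol turns into the ester, the other end becomes the aldehyde, so the two cis carbonyl groups are differentiated (NaHCO3 takes up HBr and protects the epoxide).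

Step 7
Reactants: 12 tert-butyl 2-(diethoxyphosphoryl)acetate
Product: 13 tert-butyl 2-(diethoxyphosphoryl)-3-hydroxypropanoate (racemic)
Conditions: 37% aq. CH2O (1.0 equiv), K2CO3 (0.2 equiv), THF, 0 °C
Reagents that add atoms: formaldehyde, C=O
Why: Base-catalysed hydroxymethylation (aldol-type addition of the phosphonoacetate to formaldehyde); the new centre is lost in the olefination.

Step 8
Reactants: 11 aldehyde methyl ester; 13 hydroxymethyl phosphonate
Product: 15 tert-butyl (5aR,6S,9R,9aS)-1-oxo-6-(propan-2-yl)-1,3,5a,6,7,8-hexahydro-9aH-spiro[2-benzoxepine-9,2'-oxirane]-4-carboxylate, via hydroxy diester 14 (not isolated)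
Conditions: LiCl, DBU, MeCN, 0 to 45 °C
Reagents that add atoms: none
Why: Masamune–Roush Horner–Wadsworth–Emmons olefination gives the (E)-acrylate (ring carbon cis to CH2OH), whose primary hydroxyl then lactonizes onto the cis methyl ester (DBU-promoted transesterification); no stereocentre is touched.

Step 9
Reactants: 5 (S)-cryptone
Product: 17 (3S,4S)-3-ethenyl-4-(propan-2-yl)cyclohex-1-en-1-yl trifluoromethanesulfonate, via magnesium enolate 16 (not isolated)
Conditions: CH2=CHMgBr, CuBr·SMe2 (10 mol%), THF, −78 °C; then 2-[N,N-bis(trifluoromethylsulfonyl)amino]-5-chloropyridine, −78 to 0 °C; aq. NH4Cl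
Reagents that add atoms: vinylmagnesium bromide, C=C[Mg]Br; 2-[N,N-bis(trifluoromethylsulfonyl)amino]-5-chloropyridine, Clc1ccc(N(S(=O)(=O)C(F)(F)F)S(=O)(=O)C(F)(F)F)nc1
Why: Copper-catalysed conjugate addition trans to the adjacent isopropyl group, then O-triflation of the regiodefined enolate (Comins-type triflation), which fixes the later ring double bond.

Step 10
Reactants: 17 vinyl enol triflate
Product: 18 (3S,4S)-3-formyl-4-(propan-2-yl)cyclohex-1-en-1-yl trifluoromethanesulfonate
Conditions: O3, CH2Cl2, −78 °C (stopped at first excess); then Me2S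
Reagents that add atoms: ozone, [O-][O+]=O
Why: Chemoselective ozonolysis of the electron-rich terminal vinyl group; the electron-poor enol triflate double bond is not attacked.

Step 11
Reactants: 18 aldehyde enol triflate; 13 hydroxymethyl phosphonate
Product: 19 tert-butyl (2E)-2-(hydroxymethyl)-3-[(1R,6S)-6-(propan-2-yl)-3-(trifluoromethanesulfonyloxy)cyclohex-2-en-1-yl]prop-2-enoate
Conditions: LiCl, DBU, MeCN, 0 to 20 °C
Reagents that add atoms: none
Why: Horner–Wadsworth–Emmons olefination under mild Masamune–Roush conditions, E-selective for the α-branched aldehyde; the trans ring centre is the thermodynamic one and is kept.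

Step 12
Reactants: 19 enol triflate acrylate
Product: 20 tert-butyl (2E)-2-(hydroxymethyl)-3-[(1S,6S)-3-(hydroxymethyl)-6-(propan-2-yl)cyclohex-2-en-1-yl]prop-2-enoate
Conditions: Bu3SnCH2OH, Pd(PPh3)4 (5 mol%), LiCl, 1,4-dioxane, 90 °C
Reagents that add atoms: (tributylstannyl)methanol, CCCC[Sn](CCCC)(CCCC)CO
Why: Migita–Kosugi–Stille hydroxymethylation of the enol triflate with retention of the double-bond position; no stereocentre is touched.

Step 13
Reactants: 20 diol tert-butyl ester
Product: 21 (2E)-2-(hydroxymethyl)-3-[(1S,6S)-3-(hydroxymethyl)-6-(propan-2-yl)cyclohex-2-en-1-yl]prop-2-enoic acid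
Conditions: 85% aq. H3PO4, toluene, 25 °C
Reagents that add atoms: none
Why: Mild acidolysis of the tert-butyl ester (alkyl–oxygen cleavage) that leaves the allylic alcohols and the alkenes alone.

Step 14
Reactants: 15 spiro-epoxy lactone; 21 diol acid
Product: 22 tert-butyl (5aR,6S,9R,9aS)-9-hydroxy-9-[({(2E)-2-(hydroxymethyl)-3-[(1S,6S)-3-(hydroxymethyl)-6-(propan-2-yl)cyclohex-2-en-1-yl]prop-2-enoyl}oxy)methyl]-1-oxo-6-(propan-2-yl)-1,3,5a,6,7,8,9,9a-octahydro-2-benzoxepine-4-carboxylate
Conditions: Cs2CO3 (0.3 equiv), DMF, 60 °C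
Reagents that add atoms: none
Why: SN2 opening of the epoxide at its CH2 by the caesium carboxylate (alkoxides of the free alcohols are not formed); the tertiary C–O bond is not broken, so the carbinol keeps the configuration set in step 4.

Step 15
Reactants: 22 tert-butyl ester
Product: 23 (5aR,6S,9R,9aS)-9-hydroxy-9-[({(2E)-2-(hydroxymethyl)-3-[(1S,6S)-3-(hydroxymethyl)-6-(propan-2-yl)cyclohex-2-en-1-yl]prop-2-enoyl}oxy)methyl]-1-oxo-6-(propan-2-yl)-1,3,5a,6,7,8,9,9a-octahydro-2-benzoxepine-4-carboxylic acid (CNP0361406.4)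
Conditions: 85% aq. H3PO4, toluene, 25 °C
Reagents that add atoms: none
Why: Acidolysis of the tert-butyl ester under conditions that spare the lactone, the acrylate ester and the tertiary and allylic alcohols; no stereocentre is affected.

**Compound list**
1 | 3-methylbutanal | CC(C)CC=O | starting material
2 | but-3-en-2-one | CC(=O)C=C | starting material
3 | (2S)-5-oxo-2-(propan-2-yl)hexanal | CC(C)[C@@H](C=O)CCC(C)=O | intermediate
4 | (4S)-3-hydroxy-4-(propan-2-yl)cyclohexan-1-one (ketol, both C3 epimers, not isolated) | CC(C)[C@@H]1CCC(=O)CC1O | intermediate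
5 | (4S)-4-(propan-2-yl)cyclohex-2-en-1-one ((S)-cryptone) | CC(C)[C@@H]1CCC(=O)C=C1 | intermediate
6 | 3-bromo-2H-pyran-2-one | O=C1OC=CC=C1Br | starting material
7 | endo Diels–Alder adduct, 4-bromo-8-(propan-2-yl)hexahydro-1H-1,4-ethenoisochromene-3,5-dione (8S; bridge bonds cis to each other, trans to isopropyl) | CC(C)[C@@H]1CCC(=O)[C@H]2[C@]3(Br)C(=O)O[C@@H](C=C3)[C@@H]12 | intermediate
8 | 4-bromo-8-(propan-2-yl)hexahydrospiro[1,4-ethenoisochromene-5,2'-oxiran]-3-one (oxirane O syn to the bridge bonds) | CC(C)[C@@H]1CC[C@]2(CO2)[C@H]3[C@]4(Br)C(=O)O[C@@H](C=C4)[C@@H]13 | intermediate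
9 | (1R,4S,4aS,8aS)-8-bromo-4-(propan-2-yl)-3,4,4a,8a-tetrahydro-2H-spiro[naphthalene-1,2'-oxirane] | CC(C)[C@@H]1CC[C@]2(CO2)[C@H]3C(Br)=CC=C[C@@H]13 | intermediate
10 | (3R,4S,5S,6S)-5-formyl-6-(propan-2-yl)-1-oxaspiro[2.5]octane-4-carbonyl bromide (not isolated) | CC(C)[C@@H]1CC[C@]2(CO2)[C@@H](C(Br)=O)[C@H]1C=O | intermediate
11 | methyl (3R,4S,5S,6S)-5-formyl-6-(propan-2-yl)-1-oxaspiro[2.5]octane-4-carboxylate | CC(C)[C@@H]1CC[C@]2(CO2)[C@@H](C(=O)OC)[C@H]1C=O | intermediate
12 | tert-butyl 2-(diethoxyphosphoryl)acetate | CCOP(=O)(OCC)CC(=O)OC(C)(C)C | starting material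
13 | tert-butyl 2-(diethoxyphosphoryl)-3-hydroxypropanoate (racemic) | CCOP(=O)(OCC)C(CO)C(=O)OC(C)(C)C | intermediate
14 | methyl (3R,4S,5R,6S)-5-[(1E)-3-tert-butoxy-2-(hydroxymethyl)-3-oxoprop-1-en-1-yl]-6-(propan-2-yl)-1-oxaspiro[2.5]octane-4-carboxylate (not isolated) | CC(C)[C@@H]1CC[C@]2(CO2)[C@@H](C(=O)OC)[C@H]1/C=C(\CO)C(=O)OC(C)(C)C | intermediate
15 | tert-butyl (5aR,6S,9R,9aS)-1-oxo-6-(propan-2-yl)-1,3,5a,6,7,8-hexahydro-9aH-spiro[2-benzoxepine-9,2'-oxirane]-4-carboxylate | CC(C)[C@@H]1CC[C@]2(CO2)[C@H]3C(=O)OCC(C(=O)OC(C)(C)C)=C[C@@H]13 | intermediate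
16 | bromo{[(3S,4S)-3-ethenyl-4-(propan-2-yl)cyclohex-1-en-1-yl]oxy}magnesium (not isolated) | CC(C)[C@@H]1CCC(O[Mg]Br)=C[C@H]1C=C | intermediate
17 | (3S,4S)-3-ethenyl-4-(propan-2-yl)cyclohex-1-en-1-yl trifluoromethanesulfonate | CC(C)[C@@H]1CCC(OS(=O)(=O)C(F)(F)F)=C[C@H]1C=C | intermediate
18 | (3S,4S)-3-formyl-4-(propan-2-yl)cyclohex-1-en-1-yl trifluoromethanesulfonate | CC(C)[C@@H]1CCC(OS(=O)(=O)C(F)(F)F)=C[C@H]1C=O | intermediate
19 | tert-butyl (2E)-2-(hydroxymethyl)-3-[(1R,6S)-6-(propan-2-yl)-3-(trifluoromethanesulfonyloxy)cyclohex-2-en-1-yl]prop-2-enoate | CC(C)[C@@H]1CCC(OS(=O)(=O)C(F)(F)F)=C[C@H]1/C=C(\CO)C(=O)OC(C)(C)C | intermediate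
20 | tert-butyl (2E)-2-(hydroxymethyl)-3-[(1S,6S)-3-(hydroxymethyl)-6-(propan-2-yl)cyclohex-2-en-1-yl]prop-2-enoate | CC(C)[C@@H]1CCC(CO)=C[C@H]1/C=C(\CO)C(=O)OC(C)(C)C | intermediate
21 | (2E)-2-(hydroxymethyl)-3-[(1S,6S)-3-(hydroxymethyl)-6-(propan-2-yl)cyclohex-2-en-1-yl]prop-2-enoic acid | CC(C)[C@@H]1CCC(CO)=C[C@H]1/C=C(\CO)C(=O)O | intermediate
22 | tert-butyl ester of the target (name as in step 14) | CC(C)[C@@H]1CC[C@](O)(COC(=O)/C(=C/[C@@H]2C=C(CO)CC[C@H]2C(C)C)CO)[C@H]2C(=O)OCC(C(=O)OC(C)(C)C)=C[C@@H]12 | intermediate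
23 | CNP0361406.4 (name as in step 15) | CC(C)[C@@H]1CC[C@](O)(COC(=O)/C(=C/[C@@H]2C=C(CO)CC[C@H]2C(C)C)CO)[C@H]2C(=O)OCC(C(=O)O)=C[C@@H]12 | target

**Totals**
Total steps: 15. Longest linear sequence: 9 steps (1, 2, 3, 4, 5, 6, 8, 14, 15; the acid branch 1, 2, 9–13, 14, 15 is equally long).

**Steps most likely to fail, with fallbacks**

Step 3 (Diels–Alder). A 1,2-disubstituted cyclic enone is a weak dienophile and the orientation is argued only by analogy with acrylates. The fallback sets out from 5 and returns at 11. Enone–alkyne [2+2] photocycloaddition of 5 with acetylene (hν 350 nm, CH2Cl2, −70 °C) gives the cis-fused cyclobutene ketone F1, with the four-membered ring trans to isopropyl. Corey–Chaykovsky epoxidation (Me3SI, KN(SiMe3)2) from the convex face gives spiro-epoxide F2. Unsymmetrical ozonolysis of the cyclobutene (O3, CH2Cl2/MeOH, NaHCO3, −78 °C; then Ac2O, Et3N) gives aldehyde ester 11, separated from its regioisomer.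

Step 8 (olefination with the hydroxymethyl phosphonate, then seven-membered lactonization beside a base-sensitive epoxy ester). The fallback sets out from 9 and returns at 15, and closes the ring by olefination instead of lactonization. Compound 9 is ozonized in CH2Cl2 alone at −78 °C, the acyl bromide 10 is trapped with alcohol 13 and pyridine before Me2S is added, and this gives phosphonoester aldehyde F3. Intramolecular Horner–Wadsworth–Emmons reaction (LiCl, iPr2NEt, MeCN, 2 mM, 20 °C) then gives 15.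

Step 14 (carboxylate opening of a 2,2-disubstituted epoxide with the full acid half). The fallback sets out from 15 (and from 20 for the acid partner) and returns at 22, replacing epoxide opening by acylation of a diol. Caesium formate (HCOOCs, DMF, 60 °C) opens 15 to hydroxy formate F4, and KHCO3 in MeOH at 0 °C removes the formyl group to give diol F5. Diol ester 20 is silylated (TBSCl, imidazole) to bis-silyl ether F6, and its tert-butyl ester is cleaved (TMSOTf, 2,6-lutidine, then water) to bis-silyl acid F7. Yamaguchi esterification (2,4,6-trichlorobenzoyl chloride, Et3N, then 4-(dimethylamino)pyridine) of the primary hydroxyl of F5 with F7 gives bis-silyl ester F8. HF·pyridine removes both silyl ethers to give 22.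

**Further compounds**
F1 | step 3 | (5S)-5-(propan-2-yl)-cis-bicyclo[4.2.0]oct-7-en-2-one, cyclobutene trans to isopropyl | CC(C)[C@@H]1CCC(=O)[C@H]2C=C[C@@H]12
F2 | step 3 | spiro-epoxide of F1, oxirane O cis to the cyclobutene bonds | CC(C)[C@@H]1CC[C@]2(CO2)[C@H]3C=C[C@@H]13
F3 | step 8 | 3-tert-butoxy-2-(diethoxyphosphoryl)-3-oxopropyl (3R,4S,5S,6S)-5-formyl-6-(propan-2-yl)-1-oxaspiro[2.5]octane-4-carboxylate (epimers at the phosphonate carbon) | CC(C)[C@@H]1CC[C@]2(CO2)[C@@H](C(=O)OCC(P(=O)(OCC)OCC)C(=O)OC(C)(C)C)[C@H]1C=O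
F4 | step 14 | tert-butyl (5aR,6S,9R,9aS)-9-[(formyloxy)methyl]-9-hydroxy-1-oxo-6-(propan-2-yl)-1,3,5a,6,7,8,9,9a-octahydro-2-benzoxepine-4-carboxylate | CC(C)[C@@H]1CC[C@](O)(COC=O)[C@H]2C(=O)OCC(C(=O)OC(C)(C)C)=C[C@@H]12
F5 | step 14 | tert-butyl (5aR,6S,9R,9aS)-9-hydroxy-9-(hydroxymethyl)-1-oxo-6-(propan-2-yl)-1,3,5a,6,7,8,9,9a-octahydro-2-benzoxepine-4-carboxylate | CC(C)[C@@H]1CC[C@](O)(CO)[C@H]2C(=O)OCC(C(=O)OC(C)(C)C)=C[C@@H]12
F6 | step 14 | bis(tert-butyldimethylsilyl) ether of 20 | CC(C)[C@@H]1CCC(CO[Si](C)(C)C(C)(C)C)=C[C@H]1/C=C(\CO[Si](C)(C)C(C)(C)C)C(=O)OC(C)(C)C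
F7 | step 14 | bis(tert-butyldimethylsilyl) ether of 21 | CC(C)[C@@H]1CCC(CO[Si](C)(C)C(C)(C)C)=C[C@H]1/C=C(\CO[Si](C)(C)C(C)(C)C)C(=O)O
F8 | step 14 | bis(tert-butyldimethylsilyl) ether of 22 (both primary allylic hydroxyls of the acyl part silylated) | CC(C)[C@@H]1CC[C@](O)(COC(=O)/C(=C/[C@@H]2C=C(CO[Si](C)(C)C(C)(C)C)CC[C@H]2C(C)C)CO[Si](C)(C)C(C)(C)C)[C@H]2C(=O)OCC(C(=O)OC(C)(C)C)=C[C@@H]12
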